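The route rests on cutting the diaryl ether bond C8–O–C1' and on making ring C, the pentylresorcinol ring, temporarily electron-poor. C2' and C4' of ring C stand ortho and para to the ether carbon C1'. As formyl carbons they let the C8 phenoxide of the isocoumarin (rings A and B) displace fluoride at C1'. One twofold Dakin oxidation then replaces both C–CHO bonds by C–O bonds, so the acceptor ring becomes the 2',4'-diol in a single operation. The substrate of that oxidation is 8-(2,4-diformyl-6-pentylphenoxy)-6-methoxy-3-pentylisocoumarin, joined from two fragments by SNAr; cleavage of the O6 methyl ether ends the route.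

Key step: step 9

Remark: the target has no stereocentre; unprimed locants refer to the isocoumarin (ring A the benzo ring, ring B the pyranone ring), primed locants to the phenoxy ring C with C1' as the ether carbon.

Step 1
Reactants: 1 3-bromo-4-fluorobenzaldehyde
Product: 2 2-(3-bromo-4-fluorophenyl)-1,3-dioxolane
Conditions: HOCH2CH2OH (1.5 equiv), p-TsOH·H2O (cat.), toluene, reflux, azeotropic removal of H2O
Reagents that add atoms: ethylene glycol, OCCO
Why: Acid-catalysed acetalisation with azeotropic water removal should mask the formyl group as a base-stable dioxolane so that the ring can be metalated in step 2.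

Step 2
Reactants: 2 2-(3-bromo-4-fluorophenyl)-1,3-dioxolane
Product: 4 3-bromo-5-(1,3-dioxolan-2-yl)-2-fluorobenzaldehyde, via aryllithium 3 (not isolated)
Conditions: LiN(iPr)2 (1.1 equiv), THF, −78 °C; DMF, −78 to −40 °C; aq NH4Cl
Reagents that add atoms: N,N-dimethylformamide, CN(C)C=O
Why: Directed ortho-lithiation followed by formylation with DMF should occur at the only ring proton ortho to fluorine, which is also acidified by the meta bromine, while the amide base neither exchanges the C–Br bond nor attacks the dioxolane at −78 °C and the cold aryllithium does not lose LiF.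

Step 3
Reactants: 4 3-bromo-5-(1,3-dioxolan-2-yl)-2-fluorobenzaldehyde; 5 pentylzinc bromide
Product: 7 4-fluoro-5-pentylbenzene-1,3-dicarbaldehyde, via acetal aldehyde 6 (not isolated)
Conditions: Pd(OAc)2 (2 mol%), SPhos (4 mol%), THF, rt to 40 °C; then 2 M HCl, 40 °C
Reagents that add atoms: water, O
Why: In this Negishi coupling, zerovalent palladium formed in situ from Pd(OAc)2 and the biarylphosphine SPhos should insert into the C–Br bond, the primary alkylzinc halide transmetalates without touching the aldehyde, reductive elimination outruns β-hydride elimination, and the dilute acid added afterwards hydrolyses the dioxolane.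

Step 4
Reactants: 8 hexanoyl chloride; 9 N,O-dimethylhydroxylamine hydrochloride
Product: 10 N-methoxy-N-methylhexanamide
Conditions: Et3N (2.2 equiv), CH2Cl2, 0 °C to rt
Reagents that add atoms: none
Why: Acylation of the amine by the acid chloride (nucleophilic acyl substitution) should give cleanly the N-methoxy-N-methylamide needed for a ketone synthesis that stops after one addition.

Step 5
Reactants: 11 methyl 2,4-dimethoxy-6-methylbenzoate; 10 N-methoxy-N-methylhexanamide
Product: 13 methyl 2,4-dimethoxy-6-(2-oxoheptyl)benzoate, via benzylic lithium 12 (not isolated)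
Conditions: LiN(iPr)2 (1.2 equiv), THF, −78 °C (11 added to the base); 10, −78 to 0 °C; aq NH4Cl
Reagents that add atoms: none
Why: Lateral lithiation of the ortho-toluate, whose benzylic anion is stabilised by the ortho ester, is followed by a Weinreb ketone synthesis in which the chelated adduct releases the ketone only on work-up, so neither a second addition nor proton transfer to an enolisable product should consume the anion.

Step 6
Reactants: 13 methyl 2,4-dimethoxy-6-(2-oxoheptyl)benzoate
Product: 14 6,8-dimethoxy-3-pentylisocoumarin
Conditions: p-TsOH·H2O (10 mol%), toluene, reflux, MeOH distilled off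
Reagents that add atoms: none
Why: In this acid-catalysed enol lactonisation the enol of the benzylic ketone attacks the neighbouring ester carbonyl (6-exo-trig acyl transfer), and loss of MeOH is driven by distillation and by formation of the conjugated 2-benzopyran-1-one.

Step 7
Reactants: 14 6,8-dimethoxy-3-pentylisocoumarin
Product: 15 8-hydroxy-6-methoxy-3-pentylisocoumarin
Conditions: BCl3 (1.5 equiv), CH2Cl2, −78 to 0 °C; H2O
Reagents that add atoms: none
Why: In this chelation-controlled Lewis-acid ether cleavage BCl3 bridges the lactone carbonyl oxygen and the peri O8, so chloride should demethylate only that ether while the unchelated 6-methoxy group stays inert at this temperature.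

Step 8
Reactants: 15 8-hydroxy-6-methoxy-3-pentylisocoumarin; 7 4-fluoro-5-pentylbenzene-1,3-dicarbaldehyde
Product: 16 8-(2,4-diformyl-6-pentylphenoxy)-6-methoxy-3-pentylisocoumarin
Conditions: Cs2CO3 (1.5 equiv), 4 Å MS, DMF, 60 °C
Reagents that add atoms: none
Why: In this nucleophilic aromatic substitution by addition–elimination the formyl groups ortho and para to C–F in 7 stabilise the anionic σ-adduct, so even the weakly nucleophilic caesium phenoxide of 15 next to the peri carbonyl should add and expel fluoride, while dry carbonate is too poor a nucleophile to open the enol lactone.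

Step 9
Reactants: 16 8-(2,4-diformyl-6-pentylphenoxy)-6-methoxy-3-pentylisocoumarin
Product: 18 8-(2,4-dihydroxy-6-pentylphenoxy)-6-methoxy-3-pentylisocoumarin, via bis(formate) 17 (not isolated)
Conditions: mCPBA (2.5 equiv), CH2Cl2, 0 °C to rt; aq Na2S2O3 wash; then HCl (cat.), MeOH, 0 °C to rt
Reagents that add atoms: mCPBA (3-chloroperbenzoic acid), OOC(=O)c1cccc(Cl)c1
Why: In this twofold Dakin (Baeyer–Villiger) oxidation the peracid adds to each formyl carbon to give a peroxyhemiacetal, and the ring C carbon (C2' and C4' in turn) shifts from carbon to the peroxide oxygen as 3-chlorobenzoate leaves, which creates the C2'–O and C4'–O bonds as the aryl formates of 17. The closest known reaction type is the peracid oxidation of ortho- or para-aryloxybenzaldehydes obtained by SNAr to aryloxyphenyl formates, applied here to two formyl groups on one ring; no ring is closed and no stereocentre is formed. The step needs aryl instead of hydride migration at both aldehydes, and the ether oxygen on C1', ortho to C2' and para to C4', supplies the lone-pair donation that supports the migrating aryl carbon in each case, also after the first formyl group has become a formate. It also needs the C3–C4 enol lactone double bond of ring B to survive, which is expected because that bond is deactivated by conjugation of the ring oxygen with the C1 carbonyl, while the carboxylic acid present in the reagent accelerates only the carbonyl addition. The phenols stay masked as formates until excess peracid has been destroyed by the thiosulfate wash, so the electron-rich resorcinol is never exposed to oxidant. The formates are then cleaved by acid-catalysed transesterification with MeOH and not by base, so that no C2' phenoxide arises next to the lactone carbonyl C1.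

Step 10
Reactants: 18 8-(2,4-dihydroxy-6-pentylphenoxy)-6-methoxy-3-pentylisocoumarin
Product: 19 8-(2,4-dihydroxy-6-pentylphenoxy)-6-hydroxy-3-pentylisocoumarin
Conditions: BBr3 (5 equiv), CH2Cl2, −78 °C to rt; MeOH, H2O
Reagents that add atoms: none
Why: In this Lewis-acid cleavage of the aryl methyl ether BBr3 complexes O6 and bromide attacks the methyl carbon, whereas the diaryl ether (no sp3 carbon on oxygen) and the lactone should not be cleaved, and the phenols held as borates are released on hydrolysis.

Compound list
1 | 3-bromo-4-fluorobenzaldehyde | O=Cc1ccc(F)c(Br)c1 | starting material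
2 | 2-(3-bromo-4-fluorophenyl)-1,3-dioxolane | Fc1ccc(cc1Br)C1OCCO1 | intermediate
3 | [3-bromo-5-(1,3-dioxolan-2-yl)-2-fluorophenyl]lithium (formed in the flask, not isolated) | [Li]c1cc(cc(Br)c1F)C1OCCO1 | intermediate
4 | 3-bromo-5-(1,3-dioxolan-2-yl)-2-fluorobenzaldehyde | O=Cc1cc(cc(Br)c1F)C1OCCO1 | intermediate
5 | pentylzinc bromide (solution in THF) | CCCCC[Zn]Br | starting material
6 | 5-(1,3-dioxolan-2-yl)-2-fluoro-3-pentylbenzaldehyde (formed in the flask, not isolated) | CCCCCc1cc(cc(C=O)c1F)C1OCCO1 | intermediate
7 | 4-fluoro-5-pentylbenzene-1,3-dicarbaldehyde | CCCCCc1cc(C=O)cc(C=O)c1F | intermediate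
8 | hexanoyl chloride | CCCCCC(Cl)=O | starting material
9 | N,O-dimethylhydroxylamine hydrochloride | CNOC.Cl | starting material
10 | N-methoxy-N-methylhexanamide | CCCCCC(=O)N(C)OC | intermediate
11 | methyl 2,4-dimethoxy-6-methylbenzoate | COC(=O)c1c(C)cc(OC)cc1OC | starting material
12 | methyl 2-(lithiomethyl)-4,6-dimethoxybenzoate (formed in the flask, not isolated) | [Li]Cc1cc(OC)cc(OC)c1C(=O)OC | intermediate
13 | methyl 2,4-dimethoxy-6-(2-oxoheptyl)benzoate | CCCCCC(=O)Cc1cc(OC)cc(OC)c1C(=O)OC | intermediate
14 | 6,8-dimethoxy-3-pentylisocoumarin (6,8-dimethoxy-3-pentyl-1H-isochromen-1-one) | CCCCCc1cc2cc(OC)cc(OC)c2c(=O)o1 | intermediate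
15 | 8-hydroxy-6-methoxy-3-pentylisocoumarin | CCCCCc1cc2cc(OC)cc(O)c2c(=O)o1 | intermediate
16 | 8-(2,4-diformyl-6-pentylphenoxy)-6-methoxy-3-pentylisocoumarin | CCCCCc1cc2cc(OC)cc(Oc3c(C=O)cc(C=O)cc3CCCCC)c2c(=O)o1 | intermediate
17 | 8-[2,4-bis(formyloxy)-6-pentylphenoxy]-6-methoxy-3-pentylisocoumarin (formed in the flask, not isolated) | CCCCCc1cc2cc(OC)cc(Oc3c(OC=O)cc(OC=O)cc3CCCCC)c2c(=O)o1 | intermediate
18 | 8-(2,4-dihydroxy-6-pentylphenoxy)-6-methoxy-3-pentylisocoumarin | CCCCCc1cc2cc(OC)cc(Oc3c(O)cc(O)cc3CCCCC)c2c(=O)o1 | intermediate
19 | 8-(2,4-dihydroxy-6-pentylphenoxy)-6-hydroxy-3-pentylisocoumarin (CNP0213708.0) | CCCCCc1cc2cc(O)cc(Oc3c(O)cc(O)cc3CCCCC)c2c(=O)o1 | target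

Total step count: 10 steps. Longest linear sequence: 7 steps (steps 4 to 10, from hexanoyl chloride); the ring C branch (steps 1 to 3) joins at step 8.

Steps most likely to fail

Step 9. Each formyl group sits meta to a second acceptor, and the doubly ortho-substituted ring C is twisted, which weakens donation from the ether oxygen. Hydride migration to carboxylic acids may therefore compete with aryl migration, and forcing the oxidation may begin to consume the C3–C4 double bond of the enol lactone. The fallback moves the oxidation from aldehydes to methyl ketones, where hydride migration is impossible and aryl migrates ahead of methyl. It sets out from 7 and 15 and comes back at 18. Addition of MeMgBr to 7 (THF, −78 °C) should give the diol 1,1'-(4-fluoro-5-pentyl-1,3-phenylene)di(ethan-1-ol) F1. Oxidation with MnO2 (CH2Cl2, rt) should give the diketone 1,1'-(4-fluoro-5-pentyl-1,3-phenylene)di(ethan-1-one) F2. Substitution of its fluoride by 15 (Cs2CO3, DMSO, 80 °C) should give 8-(2,4-diacetyl-6-pentylphenoxy)-6-methoxy-3-pentylisocoumarin F3. Baeyer–Villiger oxidation (mCPBA, cat. CF3CO2H, CH2Cl2, rt) should give the diacetate 8-(2,4-diacetoxy-6-pentylphenoxy)-6-methoxy-3-pentylisocoumarin F4. Acid methanolysis (HCl, MeOH, 40 °C) then returns to the route at 18.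

Step 8. Addition of the hindered phenoxide, ion-paired to the peri carbonyl, to a fluoride flanked by formyl and pentyl may be slow, and prolonged heating with carbonate or adventitious hydroxide may open the enol lactone. The fallback replaces the stoichiometric base by a fluoride-catalysed silyl-transfer coupling; it sets out from 15 and comes back at 16. Silylation of 15 with N,O-bis(trimethylsilyl)acetamide (MeCN, 60 °C, volatiles removed) should give 6-methoxy-3-pentyl-8-(trimethylsilyloxy)isocoumarin F5. F5 is then heated with 7 and catalytic CsF in dry DMF at 60 °C. Fluoride should unmask a free, unchelated phenoxide, the substitution at C1' releases fluoride again, and fluorotrimethylsilane leaves as a gas, so no basic salt accumulates while 16 forms.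

Step 5. Proton transfer from the amide or from unlithiated ester to the benzylic anion, and Claisen-type self-condensation of the anion with 11, may erode the acylation. The fallback builds ring B from a homophthalic acid instead; it sets out from 11 and comes back at 14, bypassing steps 4 to 6. The anion 12 (LiN(iPr)2, THF, −78 °C) is quenched with CO2, a non-enolisable electrophile that reacts at once, to give [3,5-dimethoxy-2-(methoxycarbonyl)phenyl]acetic acid F6. Saponification (KOH, aq EtOH, reflux) should give 3,5-dimethoxyhomophthalic acid F7. Heating F7 with hexanoyl chloride 8 (neat, 200 °C) should give 14 through C-acylation of the derived anhydride, ring closure through the enol oxygen and decarboxylation.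

Further compounds
F1 | step 9 | 1,1'-(4-fluoro-5-pentyl-1,3-phenylene)di(ethan-1-ol), mixture of diastereomers | CCCCCc1cc(cc(C(C)O)c1F)C(C)O
F2 | step 9 | 1,1'-(4-fluoro-5-pentyl-1,3-phenylene)di(ethan-1-one) | CCCCCc1cc(cc(C(C)=O)c1F)C(C)=O
F3 | step 9 | 8-(2,4-diacetyl-6-pentylphenoxy)-6-methoxy-3-pentylisocoumarin | CCCCCc1cc2cc(OC)cc(Oc3c(C(C)=O)cc(C(C)=O)cc3CCCCC)c2c(=O)o1
F4 | step 9 | 8-(2,4-diacetoxy-6-pentylphenoxy)-6-methoxy-3-pentylisocoumarin | CCCCCc1cc2cc(OC)cc(Oc3c(OC(C)=O)cc(OC(C)=O)cc3CCCCC)c2c(=O)o1
F5 | step 8 | 6-methoxy-3-pentyl-8-(trimethylsilyloxy)isocoumarin | CCCCCc1cc2cc(OC)cc(O[Si](C)(C)C)c2c(=O)o1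
F6 | step 5 | [3,5-dimethoxy-2-(methoxycarbonyl)phenyl]acetic acid | COC(=O)c1c(CC(O)=O)cc(OC)cc1OC
F7 | step 5 | 3,5-dimethoxyhomophthalic acid (2-(carboxymethyl)-4,6-dimethoxybenzoic acid) | OC(=O)Cc1cc(OC)cc(OC)c1C(O)=O
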